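**Plan**

- Retrosynthesis: the silyl and methoxymethyl groups are removed, the allyl groups on rings C and D are cut back to aryl chlorides, and the C4 allyl group is returned to O7 (para-Claisen). The dihydrofuran ring is then cut at C3–C3a and O1–C7a, giving ring A/D iodide 6 and ring B/C epoxide 14.
- Enabling feature: O1 and C3 sit on the adjacent ring A carbons C7a and C3a, and C7, the other neighbour of C7a, carries oxygen. An iodide at C7a therefore has one blocked ortho position (C7–O) and one free ortho C–H (C3a), the pattern a palladium–norbornene relay needs to alkylate C3a and then etherify C7a.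
- Forward order: 6 (steps 1–3) and 14 (steps 4–9, ring B–ring C bond by Suzuki coupling) are made separately. Step 10 joins them and closes the dihydrofuran ring, the only ring formed. Steps 11–15 free O7, move an allyl group from O7 to C4, allylate both chlorides and deprotect.
- Stereochemistry: Sharpless epoxidation with L-(+)-DIPT sets (2S,3S) in 13. Step 10 keeps C2 and inverts C3, turning the trans-epoxide into the cis-(2R,3S) dihydrobenzofuran; no later step touches either centre.

Key step: step 10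

Remark: locants follow 2,3-dihydro-1-benzofuran numbering (O1, C2, C3, C3a, C4–C7, C7a); (5-chloro-2-hydroxyphenyl)boronic acid is assumed to be a stock reagent.

**Route**

Step 1
Reactants: 1 2-iodophenol
Product: 2 2-iodophenyl N,N-diethylcarbamate
Conditions: ClC(O)NEt2, K2CO3, MeCN, reflux
Reagents that add atoms: N,N-diethylcarbamoyl chloride, CCN(CC)C(Cl)=O
Why: O-carbamoylation of a phenoxide (nucleophilic acyl substitution) is routine and installs the group that later directs lithiation, blocks C7 and withstands carbonate base.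

Step 2
Reactants: 2 2-iodophenyl N,N-diethylcarbamate, 3 4-chlorophenol
Product: 4 2-(4-chlorophenoxy)phenyl N,N-diethylcarbamate
Conditions: CuI (10 mol %), picolinic acid (20 mol %), K3PO4, DMSO, 90 °C
Reagents that add atoms: none
Why: Ullmann-type diaryl ether coupling with the copper–picolinic acid catalyst joins phenols to ortho-substituted aryl iodides and leaves the C–Cl bond and the carbamate untouched.

Step 3
Reactants: 4 2-(4-chlorophenoxy)phenyl N,N-diethylcarbamate
Product: 6 2-(4-chlorophenoxy)-6-iodophenyl N,N-diethylcarbamate, via aryllithium 5 (not isolated)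
Conditions: s-BuLi, TMEDA, THF, −78 °C; then I2, −78 °C to rt
Reagents that add atoms: iodine, II
Why: Directed ortho-metalation succeeds because the O-carbamate is the strongest directing group present and has a single free ortho position, −78 °C suppresses the anionic ortho-Fries shift, and the aryllithium is trapped by iodine.

Step 4
Reactants: 7 4-hydroxy-3-iodobenzaldehyde, 8 (5-chloro-2-hydroxyphenyl)boronic acid
Product: 9 5'-chloro-2',6-dihydroxy-[1,1'-biphenyl]-3-carbaldehyde
Conditions: Pd(PPh3)4 (3 mol %), Na2CO3, DME/H2O, 80 °C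
Reagents that add atoms: none
Why: Suzuki–Miyaura coupling with a triphenylphosphine catalyst engages only the C–I bond and tolerates free phenols in aqueous carbonate.

Step 5
Reactants: 9 5'-chloro-2',6-dihydroxy-[1,1'-biphenyl]-3-carbaldehyde
Product: 10 5'-chloro-2',6-bis(methoxymethoxy)-[1,1'-biphenyl]-3-carbaldehyde
Conditions: MOMCl, i-Pr2NEt, CH2Cl2, 0 °C to rt
Reagents that add atoms: chloromethyl methyl ether, COCCl
Why: O-alkylation of both phenols with chloromethyl methyl ether (Williamson-type acetal formation) gives ethers stable to base, hydride and heat and removable with acid at the end.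

Step 6
Reactants: 10 5'-chloro-2',6-bis(methoxymethoxy)-[1,1'-biphenyl]-3-carbaldehyde
Product: 11 ethyl (E)-3-[5'-chloro-2',6-bis(methoxymethoxy)-[1,1'-biphenyl]-3-yl]prop-2-enoate
Conditions: (EtO)2P(O)CH2CO2Et, NaH, THF, 0 °C to rt
Reagents that add atoms: triethyl phosphonoacetate, CCOC(=O)CP(=O)(OCC)OCC
Why: Horner–Wadsworth–Emmons olefination of an aryl aldehyde with a stabilised phosphonate reliably gives the E-enoate.

Step 7
Reactants: 11 ethyl (E)-3-[5'-chloro-2',6-bis(methoxymethoxy)-[1,1'-biphenyl]-3-yl]prop-2-enoate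
Product: 12 (E)-3-[5'-chloro-2',6-bis(methoxymethoxy)-[1,1'-biphenyl]-3-yl]prop-2-en-1-ol
Conditions: i-Bu2AlH, CH2Cl2, −78 °C
Reagents that add atoms: none
Why: 1,2-Reduction of an enoate by the aluminium hydride gives the E-allylic alcohol without touching the acetals or the aryl chloride.

Step 8
Reactants: 12 (E)-3-[5'-chloro-2',6-bis(methoxymethoxy)-[1,1'-biphenyl]-3-yl]prop-2-en-1-ol
Product: 13 [(2S,3S)-3-[5'-chloro-2',6-bis(methoxymethoxy)-[1,1'-biphenyl]-3-yl]oxiran-2-yl]methanol
Conditions: Ti(OiPr)4 (10 mol %), L-(+)-DIPT (12 mol %), t-BuOOH, 4 Å molecular sieves, CH2Cl2, −20 °C; aq. NaOH/brine work-up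
Reagents that add atoms: tert-butyl hydroperoxide, CC(C)(C)OO
Why: Sharpless asymmetric epoxidation of an E-allylic alcohol with the L-(+)-tartrate titanium catalyst delivers oxygen to the face that gives the (2S,3S)-epoxy alcohol, fixing the C2 configuration kept to the end and the C3 configuration that step 10 inverts.

Step 9
Reactants: 13 [(2S,3S)-3-[5'-chloro-2',6-bis(methoxymethoxy)-[1,1'-biphenyl]-3-yl]oxiran-2-yl]methanol
Product: 14 tert-butyl{[(2S,3S)-3-[5'-chloro-2',6-bis(methoxymethoxy)-[1,1'-biphenyl]-3-yl]oxiran-2-yl]methoxy}dimethylsilane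
Conditions: TBSCl, imidazole, CH2Cl2, 0 °C to rt
Reagents that add atoms: tert-butyldimethylsilyl chloride, CC(C)(C)[Si](C)(C)Cl
Why: Silylation of the primary alcohol under imidazole buffering leaves the acid-sensitive epoxide intact and places a bulky, electron-withdrawing silyloxymethyl group next to C2.

Step 10
Reactants: 6 2-(4-chlorophenoxy)-6-iodophenyl N,N-diethylcarbamate, 14 tert-butyl{[(2S,3S)-3-[5'-chloro-2',6-bis(methoxymethoxy)-[1,1'-biphenyl]-3-yl]oxiran-2-yl]methoxy}dimethylsilane
Product: 15 (2R,3S)-2-[(tert-butyldimethylsilyloxy)methyl]-3-[5'-chloro-2',6-bis(methoxymethoxy)-[1,1'-biphenyl]-3-yl]-6-(4-chlorophenoxy)-2,3-dihydro-1-benzofuran-7-yl N,N-diethylcarbamate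
Conditions: Pd(OAc)2 (10 mol %), P(2-furyl)3 (22 mol %), norbornene (1 equiv), Cs2CO3, MeCN, 90 °C
Reagents that add atoms: none
Why: Proposed new method: oxidative addition of the C7a–I bond of 6 to zerovalent palladium, norbornene insertion and base-assisted palladation of C3a–H give the five-membered aryl–norbornyl palladacycle of divalent palladium, which is expected to open epoxide 14 at benzylic C3 in an SN2-type oxidative addition (tetravalent palladium); C3–C3a reductive elimination, norbornene extrusion (both ortho positions now filled) and C7a–O reductive elimination from the six-membered aryl palladium alkoxide then deliver 15. The closest known reaction type is the palladium–norbornene (Catellani) annulation of ortho-substituted aryl iodides with terminal epoxides to 2-substituted 2,3-dihydrobenzofurans, in which the unsubstituted epoxide carbon is attacked; attack at the benzylic carbon of a 2,3-disubstituted epoxide is not established. The one ring is closed as a formal (3+2) annulation whose final event is intramolecular aryl C–O reductive elimination forming the five-membered ring. C3 is set by inversion of the (3S) epoxide carbon while C2 keeps its C–O bond and configuration, so the trans-epoxide maps onto the cis-(2R,3S) product. Regioselective opening relies on benzylic activation of C3 and on inductive and steric deactivation of C2 by the silyloxymethyl group; site selectivity on ring A is fixed because the carbamate oxygen at C7 blocks one ortho position and C3a is the only free one. Selectivity for C–I over the two C–Cl bonds rests on the weakly donating P(2-furyl)3 ligand.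

Step 11
Reactants: 15 (2R,3S)-2-[(tert-butyldimethylsilyloxy)methyl]-3-[5'-chloro-2',6-bis(methoxymethoxy)-[1,1'-biphenyl]-3-yl]-6-(4-chlorophenoxy)-2,3-dihydro-1-benzofuran-7-yl N,N-diethylcarbamate
Product: 16 (2R,3S)-2-[(tert-butyldimethylsilyloxy)methyl]-3-[5'-chloro-2',6-bis(methoxymethoxy)-[1,1'-biphenyl]-3-yl]-6-(4-chlorophenoxy)-2,3-dihydro-1-benzofuran-7-ol
Conditions: LiAlH4, THF, 0 to 40 °C
Reagents that add atoms: none
Why: Reductive cleavage of an aryl N,N-dialkylcarbamate by hydride attack at the carbonyl frees the O7 phenol and leaves silyl ether, acetals, aryl chlorides and both stereocentres untouched.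

Step 12
Reactants: 16 (2R,3S)-2-[(tert-butyldimethylsilyloxy)methyl]-3-[5'-chloro-2',6-bis(methoxymethoxy)-[1,1'-biphenyl]-3-yl]-6-(4-chlorophenoxy)-2,3-dihydro-1-benzofuran-7-ol
Product: 17 (2R,3S)-7-(allyloxy)-2-[(tert-butyldimethylsilyloxy)methyl]-3-[5'-chloro-2',6-bis(methoxymethoxy)-[1,1'-biphenyl]-3-yl]-6-(4-chlorophenoxy)-2,3-dihydro-1-benzofuran
Conditions: allyl bromide, K2CO3, DMF, 40 °C
Reagents that add atoms: allyl bromide, C=CCBr
Why: Williamson etherification of the only free hydroxyl group gives the aryl allyl ether needed for the sigmatropic shift.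

Step 13
Reactants: 17 (2R,3S)-7-(allyloxy)-2-[(tert-butyldimethylsilyloxy)methyl]-3-[5'-chloro-2',6-bis(methoxymethoxy)-[1,1'-biphenyl]-3-yl]-6-(4-chlorophenoxy)-2,3-dihydro-1-benzofuran
Product: 20 (2R,3S)-4-allyl-2-[(tert-butyldimethylsilyloxy)methyl]-3-[5'-chloro-2',6-bis(methoxymethoxy)-[1,1'-biphenyl]-3-yl]-6-(4-chlorophenoxy)-2,3-dihydro-1-benzofuran-7-ol, via ortho-dienone 18 (not isolated), via para-dienone 19 (not isolated)
Conditions: N,N-diethylaniline, 190 °C, sealed tube
Reagents that add atoms: none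
Why: Para-Claisen rearrangement: both positions ortho to O7 (C6 and C7a) carry oxygen, so the aromatic Claisen shift (drawn to C6; the shift to C7a converges) is followed by a Cope shift to C4, the position para to O7, and tautomerisation to the phenol, as in the classical rearrangement of allyl 2,6-dialkoxyphenyl ethers.

Step 14
Reactants: 20 (2R,3S)-4-allyl-2-[(tert-butyldimethylsilyloxy)methyl]-3-[5'-chloro-2',6-bis(methoxymethoxy)-[1,1'-biphenyl]-3-yl]-6-(4-chlorophenoxy)-2,3-dihydro-1-benzofuran-7-ol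
Product: 21 (2R,3S)-4-allyl-6-(4-allylphenoxy)-3-[5'-allyl-2',6-bis(methoxymethoxy)-[1,1'-biphenyl]-3-yl]-2-[(tert-butyldimethylsilyloxy)methyl]-2,3-dihydro-1-benzofuran-7-ol
Conditions: allylB(pin), Pd(OAc)2 (5 mol %), SPhos (10 mol %), K3PO4, THF/H2O, 70 °C
Reagents that add atoms: allylboronic acid pinacol ester, C=CCB1OC(C)(C)C(C)(C)O1
Why: Suzuki–Miyaura allylation of unactivated aryl chlorides is enabled by the electron-rich biarylphosphine, tolerates the free phenol as its phenoxide and replaces both chlorides by allyl groups.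

Step 15
Reactants: 21 (2R,3S)-4-allyl-6-(4-allylphenoxy)-3-[5'-allyl-2',6-bis(methoxymethoxy)-[1,1'-biphenyl]-3-yl]-2-[(tert-butyldimethylsilyloxy)methyl]-2,3-dihydro-1-benzofuran-7-ol
Product: 22 Magnolignan H, (2R,3S)-4-allyl-6-(4-allylphenoxy)-3-(5'-allyl-2',6-dihydroxy-[1,1'-biphenyl]-3-yl)-2-(hydroxymethyl)-2,3-dihydro-1-benzofuran-7-ol
Conditions: HCl (3 M in MeOH), 40 °C
Reagents that add atoms: none
Why: Acid-catalysed methanolysis cleaves the two aryl methoxymethyl acetals and the primary silyl ether in one operation, while the terminal alkenes and the non-benzylic C2–O1 bond are inert, so neither stereocentre can epimerise.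

**Compound list**

1 | 2-iodophenol | Oc1ccccc1I | starting material
2 | 2-iodophenyl N,N-diethylcarbamate | CCN(CC)C(=O)Oc1ccccc1I | intermediate
3 | 4-chlorophenol | Oc1ccc(Cl)cc1 | starting material
4 | 2-(4-chlorophenoxy)phenyl N,N-diethylcarbamate | CCN(CC)C(=O)Oc1ccccc1Oc1ccc(Cl)cc1 | intermediate
5 | 2-(4-chlorophenoxy)-6-lithiophenyl N,N-diethylcarbamate (not isolated) | CCN(CC)C(=O)Oc1c([Li])cccc1Oc1ccc(Cl)cc1 | intermediate
6 | 2-(4-chlorophenoxy)-6-iodophenyl N,N-diethylcarbamate | CCN(CC)C(=O)Oc1c(I)cccc1Oc1ccc(Cl)cc1 | intermediate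
7 | 4-hydroxy-3-iodobenzaldehyde | O=Cc1ccc(O)c(I)c1 | starting material
8 | (5-chloro-2-hydroxyphenyl)boronic acid | OB(O)c1cc(Cl)ccc1O | starting material
9 | 5'-chloro-2',6-dihydroxy-[1,1'-biphenyl]-3-carbaldehyde | O=Cc1ccc(O)c(-c2cc(Cl)ccc2O)c1 | intermediate
10 | 5'-chloro-2',6-bis(methoxymethoxy)-[1,1'-biphenyl]-3-carbaldehyde | O=Cc1ccc(OCOC)c(-c2cc(Cl)ccc2OCOC)c1 | intermediate
11 | ethyl (E)-3-[5'-chloro-2',6-bis(methoxymethoxy)-[1,1'-biphenyl]-3-yl]prop-2-enoate | CCOC(=O)/C=C/c1ccc(OCOC)c(-c2cc(Cl)ccc2OCOC)c1 | intermediate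
12 | (E)-3-[5'-chloro-2',6-bis(methoxymethoxy)-[1,1'-biphenyl]-3-yl]prop-2-en-1-ol | OC/C=C/c1ccc(OCOC)c(-c2cc(Cl)ccc2OCOC)c1 | intermediate
13 | [(2S,3S)-3-[5'-chloro-2',6-bis(methoxymethoxy)-[1,1'-biphenyl]-3-yl]oxiran-2-yl]methanol | OC[C@@H]1O[C@H]1c1ccc(OCOC)c(-c2cc(Cl)ccc2OCOC)c1 | intermediate
14 | tert-butyl{[(2S,3S)-3-[5'-chloro-2',6-bis(methoxymethoxy)-[1,1'-biphenyl]-3-yl]oxiran-2-yl]methoxy}dimethylsilane | CC(C)(C)[Si](C)(C)OC[C@@H]1O[C@H]1c1ccc(OCOC)c(-c2cc(Cl)ccc2OCOC)c1 | intermediate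
15 | (2R,3S)-2-[(tert-butyldimethylsilyloxy)methyl]-3-[5'-chloro-2',6-bis(methoxymethoxy)-[1,1'-biphenyl]-3-yl]-6-(4-chlorophenoxy)-2,3-dihydro-1-benzofuran-7-yl N,N-diethylcarbamate (cis) | CCN(CC)C(=O)Oc1c(Oc2ccc(Cl)cc2)ccc2c1O[C@@H](CO[Si](C)(C)C(C)(C)C)[C@H]2c1ccc(OCOC)c(-c2cc(Cl)ccc2OCOC)c1 | intermediate
16 | (2R,3S)-2-[(tert-butyldimethylsilyloxy)methyl]-3-[5'-chloro-2',6-bis(methoxymethoxy)-[1,1'-biphenyl]-3-yl]-6-(4-chlorophenoxy)-2,3-dihydro-1-benzofuran-7-ol | Oc1c(Oc2ccc(Cl)cc2)ccc2c1O[C@@H](CO[Si](C)(C)C(C)(C)C)[C@H]2c1ccc(OCOC)c(-c2cc(Cl)ccc2OCOC)c1 | intermediate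
17 | (2R,3S)-7-(allyloxy)-2-[(tert-butyldimethylsilyloxy)methyl]-3-[5'-chloro-2',6-bis(methoxymethoxy)-[1,1'-biphenyl]-3-yl]-6-(4-chlorophenoxy)-2,3-dihydro-1-benzofuran | C=CCOc1c(Oc2ccc(Cl)cc2)ccc2c1O[C@@H](CO[Si](C)(C)C(C)(C)C)[C@H]2c1ccc(OCOC)c(-c2cc(Cl)ccc2OCOC)c1 | intermediate
18 | ortho-dienone: (2R,3S)-6-allyl-2-[(tert-butyldimethylsilyloxy)methyl]-3-[5'-chloro-2',6-bis(methoxymethoxy)-[1,1'-biphenyl]-3-yl]-6-(4-chlorophenoxy)-2,3-dihydro-1-benzofuran-7(6H)-one, C6 unassigned (not isolated) | O=C1C(CC=C)(Oc2ccc(Cl)cc2)C=CC2=C1O[C@@H](CO[Si](C)(C)C(C)(C)C)[C@H]2c1ccc(OCOC)c(-c2cc(Cl)ccc2OCOC)c1 | intermediate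
19 | para-dienone: (2R,3S)-4-allyl-2-[(tert-butyldimethylsilyloxy)methyl]-3-[5'-chloro-2',6-bis(methoxymethoxy)-[1,1'-biphenyl]-3-yl]-6-(4-chlorophenoxy)-2,3-dihydro-1-benzofuran-7(4H)-one, C4 unassigned (not isolated) | O=C1C(Oc2ccc(Cl)cc2)=CC(CC=C)C2=C1O[C@@H](CO[Si](C)(C)C(C)(C)C)[C@H]2c1ccc(OCOC)c(-c2cc(Cl)ccc2OCOC)c1 | intermediate
20 | (2R,3S)-4-allyl-2-[(tert-butyldimethylsilyloxy)methyl]-3-[5'-chloro-2',6-bis(methoxymethoxy)-[1,1'-biphenyl]-3-yl]-6-(4-chlorophenoxy)-2,3-dihydro-1-benzofuran-7-ol | Oc1c(Oc2ccc(Cl)cc2)cc(CC=C)c2c1O[C@@H](CO[Si](C)(C)C(C)(C)C)[C@H]2c1ccc(OCOC)c(-c2cc(Cl)ccc2OCOC)c1 | intermediate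
21 | (2R,3S)-4-allyl-6-(4-allylphenoxy)-3-[5'-allyl-2',6-bis(methoxymethoxy)-[1,1'-biphenyl]-3-yl]-2-[(tert-butyldimethylsilyloxy)methyl]-2,3-dihydro-1-benzofuran-7-ol | Oc1c(Oc2ccc(CC=C)cc2)cc(CC=C)c2c1O[C@@H](CO[Si](C)(C)C(C)(C)C)[C@H]2c1ccc(OCOC)c(-c2cc(CC=C)ccc2OCOC)c1 | intermediate
22 | Magnolignan H, (2R,3S)-4-allyl-6-(4-allylphenoxy)-3-(5'-allyl-2',6-dihydroxy-[1,1'-biphenyl]-3-yl)-2-(hydroxymethyl)-2,3-dihydro-1-benzofuran-7-ol | C=CCc1ccc(Oc2cc(CC=C)c3c(c2O)O[C@@H](CO)[C@H]3c2ccc(O)c(-c3cc(CC=C)ccc3O)c2)cc1 | target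

**Count and risks**

Total step count: 15. Longest linear sequence: 12 steps (steps 4–15, from 7).

Steps most likely to fail:

1. Step 10 (the proposed method). The hindered palladacycle may attack a secondary benzylic epoxide carbon too slowly, so that premature ipso termination, norbornene-containing by-products or rearrangement of the electron-rich epoxide to a carbonyl compound take over. The cis relationship would be eroded if the accumulating iodide opens the epoxide first (double inversion) or if C3 ionises. β-Hydride elimination of the palladium alkoxide could also intercept ring closure. The fallback sets out from 6 and 14 and returns at 15, forming the same two bonds one after the other by known reactions. LiN(i-Pr)2 in THF at −78 °C should trigger the halogen dance known for ortho-iodoaryl O-carbamates, moving iodine to C3a and lithium to C7a to give 6-(4-chlorophenoxy)-3-iodo-2-lithiophenyl N,N-diethylcarbamate F1. Quenching with 1,2-dibromotetrachloroethane should give 2-bromo-6-(4-chlorophenoxy)-3-iodophenyl N,N-diethylcarbamate F2. Iodine–magnesium exchange (i-PrMgCl·LiCl, THF, −40 °C) should give [2-bromo-4-(4-chlorophenoxy)-3-(diethylcarbamoyloxy)phenyl]magnesium chloride F3. With CuI (10 mol %) this should open 14 at benzylic C3 with inversion, the usual course for aryl cuprate opening of trans-3-aryl-2,3-epoxy alcohol ethers, giving (2R,3S)-3-[2-bromo-4-(4-chlorophenoxy)-3-(diethylcarbamoyloxy)phenyl]-1-(tert-butyldimethylsilyloxy)-3-[5'-chloro-2',6-bis(methoxymethoxy)-[1,1'-biphenyl]-3-yl]propan-2-ol F4. Intramolecular Ullmann etherification of the C7a bromide (CuI, 1,10-phenanthroline, Cs2CO3, toluene, 110 °C), which spares the aryl chlorides, should then close the ring to 15.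

2. Step 8. The electron-rich benzylic epoxide may be opened by isopropanol, tartrate or water under the Lewis-acidic titanium conditions or during work-up. The fallback sets out from 12 and returns at 14. Silylation first (TBSCl, imidazole, CH2Cl2) would give tert-butyl{[(E)-3-[5'-chloro-2',6-bis(methoxymethoxy)-[1,1'-biphenyl]-3-yl]prop-2-en-1-yl]oxy}dimethylsilane F5. Shi epoxidation under buffered basic conditions (KHSO5 as 2KHSO5·KHSO4·K2SO4, K2CO3, Bu4NHSO4, MeCN/dimethoxymethane/aqueous buffer of pH about 10.5, 0 °C) would then give 14 directly. The catalyst would be the L-sorbose-derived enantiomer of the fructose-based ketone, chosen because the fructose-derived ketone gives the (R,R) series from trans-β-substituted styrenes.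

3. Step 13. The second sigmatropic shift must reach C4, which is flanked by the C3 aryl group; if it is slow, loss of the allyl ether or epimerisation at C3 through vinylogous enolisation of the dienone intermediates may compete at 190 °C. The fallback sets out from 16 and returns at 21, bypassing steps 12–14. Bromination para to the free hydroxyl (NBS, CH2Cl2, −40 °C; the selectivity known for 2,6-dioxygenated phenols) should give (2R,3S)-4-bromo-2-[(tert-butyldimethylsilyloxy)methyl]-3-[5'-chloro-2',6-bis(methoxymethoxy)-[1,1'-biphenyl]-3-yl]-6-(4-chlorophenoxy)-2,3-dihydro-1-benzofuran-7-ol F6. Threefold Suzuki–Miyaura allylation of the bromide and both chlorides under the conditions of step 14 with excess allylB(pin) should then give 21.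

**Further compounds**

F1 | step 10 | 6-(4-chlorophenoxy)-3-iodo-2-lithiophenyl N,N-diethylcarbamate | CCN(CC)C(=O)Oc1c([Li])c(I)ccc1Oc1ccc(Cl)cc1
F2 | step 10 | 2-bromo-6-(4-chlorophenoxy)-3-iodophenyl N,N-diethylcarbamate | CCN(CC)C(=O)Oc1c(Br)c(I)ccc1Oc1ccc(Cl)cc1
F3 | step 10 | [2-bromo-4-(4-chlorophenoxy)-3-(diethylcarbamoyloxy)phenyl]magnesium chloride | CCN(CC)C(=O)Oc1c(Br)c([Mg]Cl)ccc1Oc1ccc(Cl)cc1
F4 | step 10 | (2R,3S)-3-[2-bromo-4-(4-chlorophenoxy)-3-(diethylcarbamoyloxy)phenyl]-1-(tert-butyldimethylsilyloxy)-3-[5'-chloro-2',6-bis(methoxymethoxy)-[1,1'-biphenyl]-3-yl]propan-2-ol | CCN(CC)C(=O)Oc1c(Oc2ccc(Cl)cc2)ccc(c1Br)[C@@H]([C@@H](O)CO[Si](C)(C)C(C)(C)C)c1ccc(OCOC)c(-c2cc(Cl)ccc2OCOC)c1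
F5 | step 8 | tert-butyl{[(E)-3-[5'-chloro-2',6-bis(methoxymethoxy)-[1,1'-biphenyl]-3-yl]prop-2-en-1-yl]oxy}dimethylsilane | CC(C)(C)[Si](C)(C)OC/C=C/c1ccc(OCOC)c(-c2cc(Cl)ccc2OCOC)c1
F6 | step 13 | (2R,3S)-4-bromo-2-[(tert-butyldimethylsilyloxy)methyl]-3-[5'-chloro-2',6-bis(methoxymethoxy)-[1,1'-biphenyl]-3-yl]-6-(4-chlorophenoxy)-2,3-dihydro-1-benzofuran-7-ol | Oc1c(Oc2ccc(Cl)cc2)cc(Br)c2c1O[C@@H](CO[Si](C)(C)C(C)(C)C)[C@H]2c1ccc(OCOC)c(-c2cc(Cl)ccc2OCOC)c1
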